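**Strategy.** The 7-oxabicyclo[2.2.1]heptane (cyclohexane C1–C6 with O7 bridging the methyl-bearing C1 and C4) is unzipped in one move: cleaving C2–C3 and O7–C4 gives an acyclic (2R,3R)-vinyl epoxide carrying an (E)-3-methylpent-3-enyl chain. Forward, BF3 opens the epoxide at its allylic carbon (future C2) under attack of the trisubstituted alkene, and the epoxide oxygen, still on C1, captures the resulting C4 cation. Both rings and the C2, C3 and C4 configurations follow from the two Sharpless-derived epoxide centres. The vinyl group, which directs ionisation, then serves as the handle for a B-alkyl Suzuki union with an (S)-linalool-derived dibromoalkene; methylation and bromoetherification complete dactylopyranoid.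

Key step: step 7

Remark: (S)-(+)-linalool of high enantiomeric purity is taken as a commercial chiral-pool material; atom labels C1–C6/O7 are those of the oxabicycle (C1 bridgehead next to the side-chain carbon C2, C3 the CHMe carbon, C4 the second bridgehead).

Step 1
Reactants: 1 3-methylbut-3-en-2-ol; 2 triethyl orthoacetate
Product: 3 ethyl (4E)-4-methylhex-4-enoate
Conditions: EtCO2H (cat.), 140 °C, EtOH distilled off
Reagents that add atoms: none
Why: Johnson–Claisen rearrangement: the mixed ketene acetal from 1 and 2 rearranges through a chair transition state with the carbinol methyl equatorial, which should give the (E)-trisubstituted alkene; no stereocentre is formed.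

Step 2
Reactants: 3 ethyl (4E)-4-methylhex-4-enoate
Product: 5 (5E)-5-methylhept-5-en-1-yne, via (4E)-4-methylhex-4-enal 4 (not isolated)
Conditions: i-Bu2AlH, CH2Cl2, −78 °C; then MeOH, K2CO3, Ohira–Bestmann reagent, −78 °C → rt
Reagents that add atoms: dimethyl (1-diazo-2-oxopropyl)phosphonate CC(=O)C(=[N+]=[N-])P(=O)(OC)OC
Why: Half-reduction of the ester gives the aldehyde (held as its aluminium hemiacetal), and the Ohira–Bestmann variant of the Seyferth–Gilbert homologation converts it in the same flask into the terminal alkyne without touching the (E)-alkene.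

Step 3
Reactants: 5 (5E)-5-methylhept-5-en-1-yne
Product: 8 (2E,6E)-3,6-dimethylocta-2,6-dien-1-ol, via alkenyldimethylalane 6 (not isolated), via lithium alkenylalanate 7 (not isolated)
Conditions: Me3Al, Cp2ZrCl2 (cat.), CH2Cl2, 0 °C → rt; n-BuLi, THF, −78 °C; (CH2O)n, → rt; aq. HCl
Reagents that add atoms: trimethylaluminium C[Al](C)C; formaldehyde (from paraformaldehyde) C=O
Why: Negishi zirconium-catalysed carboalumination adds Me–Al syn across the terminal alkyne (methyl to the internal carbon) and the derived alanate is hydroxymethylated with retention, so the new trisubstituted alkene should be (E); the isolated alkene is inert.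

Step 4
Reactants: 8 (2E,6E)-3,6-dimethylocta-2,6-dien-1-ol
Product: 9 [(2R,3R)-3-methyl-3-[(3E)-3-methylpent-3-en-1-yl]oxiran-2-yl]methanol
Conditions: Ti(O-i-Pr)4 (cat.), D-(−)-diethyl tartrate (cat.), t-BuOOH, 4 Å MS, CH2Cl2, −20 °C
Reagents that add atoms: tert-butyl hydroperoxide CC(C)(C)OO
Why: Sharpless asymmetric epoxidation is confined to the allylic-alcohol alkene, and D-(−)-tartrate should deliver oxygen to the face giving the (2R,3R)-epoxide (the enantiomeric series to the L-tartrate/geraniol case), which sets C1 and C2 of the later bicycle by catalysis.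

Step 5
Reactants: 9 epoxy alcohol
Product: 10 (2S,3R)-3-methyl-3-[(3E)-3-methylpent-3-en-1-yl]oxirane-2-carbaldehyde
Conditions: TEMPO (cat.), PhI(OAc)2, CH2Cl2, rt
Reagents that add atoms: none
Why: The oxoammonium (TEMPO/PhI(OAc)2) oxidation stops at the aldehyde under near-neutral conditions that leave the epoxide, its stereocentres and the alkene untouched (the descriptor at C2 changes only through CIP priority).

Step 6
Reactants: 10 epoxy aldehyde
Product: 11 (2R,3R)-2-ethenyl-3-methyl-3-[(3E)-3-methylpent-3-en-1-yl]oxirane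
Conditions: Ph3PCH3Br, KN(SiMe3)2, THF, −78 → 0 °C
Reagents that add atoms: methyltriphenylphosphonium bromide C[P+](c1ccccc1)(c1ccccc1)c1ccccc1.[Br-]
Why: Wittig methylenation of the epoxy aldehyde should give the vinyl oxirane; the α-centre is held in the epoxide ring and is not expected to epimerise.

Step 7
Reactants: 11 vinyl oxirane
Product: 13 (1R,2R,3R,4S)-2-ethenyl-1,3,4-trimethyl-7-oxabicyclo[2.2.1]heptane (2-endo-vinyl, 3-exo-methyl), via tertiary cyclohexyl cation 12 (not isolated)
Conditions: BF3·OEt2 (0.3 equiv), CH2Cl2, −78 °C; Et3N quench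
Reagents that add atoms: none
Why: BF3 coordinates the oxirane oxygen (O7); the C2–O7 bond, weakened by the vinyl group (incipient allyl cation), is opened anti by C3 of the (E)-trisubstituted alkene, and the tertiary C4 cation so formed (12) is captured by the boron-bound alkoxide on C1 with release of BF3, so the whole event is an isomerisation. The closest known reaction type is the Lewis-acid epoxide-initiated cation–olefin cyclisation with ether termination (the bridged-ether outcome of epoxy-olefin cyclisations), here run at the allylic carbon of a vinyl oxirane as in anti-selective π-cyclisations of vinyl oxiranes. The carbocycle C1–C6 closes 6-endo-trig at the alkene (endo mode at the epoxide, chair transition state), and the oxygen bridge then closes transannularly across C1/C4 of the cyclohexyl cation in its boat form, which completes both five-membered oxacycles at once. C1 keeps its Sharpless-derived configuration, C2 is set by inversion at the epoxide carbon (vinyl trans to O7, endo), C3 by the (E)-alkene geometry in the chair (methyl equatorial and cis to O7, exo), and C4 by the bridge, which can only form cis to the C1–O7 bond. The step needs C2–O over C1–O cleavage and ether closure over proton loss: allylic activation by the vinyl group and the fact that the alkene can reach only C2 in a six-membered array (attack at C1 would be 5-endo) should secure the first, the intramolecular alkoxide as the only nucleophile present the second.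

Step 8
Reactants: 14 (S)-(+)-linalool
Product: 15 (5S)-5-ethenyl-5-methyloxolan-2-ol (anomer mixture)
Conditions: O3 (1 equiv), CH2Cl2/MeOH, −78 °C; then Me2S
Reagents that add atoms: ozone [O-][O+]=O
Why: Ozonolysis with reductive work-up should take the electron-rich trisubstituted alkene in preference to the hindered vinyl group, and the hydroxy aldehyde closes to the lactol; the carbinol stereocentre is untouched.

Step 9
Reactants: 15 lactol
Product: 16 (3S)-6,6-dibromo-3-methylhexa-1,5-dien-3-ol
Conditions: Ph3PCHBr2Br, t-BuOK, THF, 0 °C → rt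
Reagents that add atoms: (dibromomethyl)triphenylphosphonium bromide BrC(Br)[P+](c1ccccc1)(c1ccccc1)c1ccccc1.[Br-]
Why: The ylide Ph3P=CBr2 olefinates the open hydroxy-aldehyde form of the lactol (Ramirez/Corey–Fuchs dibromoolefination run as a Wittig reaction), which avoids Appel-type activation of the tertiary allylic alcohol.

Step 10
Reactants: 13 vinyl oxabicycle; 16 dibromodienol
Product: 18 (3S,5Z)-6-bromo-3-methyl-8-[(1R,2R,3R,4S)-1,3,4-trimethyl-7-oxabicyclo[2.2.1]heptan-2-yl]octa-1,5-dien-3-ol, via B-alkyl-9-BBN 17 (not isolated)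
Conditions: 13 (slight excess), 9-BBN-H, THF, rt; then 16, PdCl2(dppf) (cat.), AsPh3, Cs2CO3, DMF/H2O, rt
Reagents that add atoms: none
Why: 9-BBN-H adds anti-Markovnikov to the only alkene of 13, and the B-alkyl Suzuki–Miyaura coupling should occur at the C–Br bond trans to the chain of 16 (less hindered oxidative addition), placing the new chain trans and leaving the cis bromide for the next step.

Step 11
Reactants: 18 (Z)-bromoalkene
Product: 19 (3S,5E)-3,6-dimethyl-8-[(1R,2R,3R,4S)-1,3,4-trimethyl-7-oxabicyclo[2.2.1]heptan-2-yl]octa-1,5-dien-3-ol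
Conditions: Me2Zn (excess), Pd(P(t-Bu)3)2 (cat.), THF, 0 °C → rt
Reagents that add atoms: dimethylzinc C[Zn]C
Why: Negishi coupling of the remaining alkenyl bromide with Me2Zn under this catalyst should proceed with retention and give the (E)-trisubstituted alkene; the free hydroxyl is only deprotonated.

Step 12
Reactants: 19 dienol
Product: 20 dactylopyranoid
Conditions: 2,4,4,6-tetrabromocyclohexa-2,5-dienone, MeNO2, 0 °C
Reagents that add atoms: 2,4,4,6-tetrabromocyclohexa-2,5-dien-1-one O=C1C(Br)=CC(Br)(Br)C=C1Br
Why: Bromonium formation at the trisubstituted alkene and Markovnikov 6-endo capture by the tertiary hydroxyl (bromoetherification) is an anti addition to the (E)-alkene, which fixes the CHBr centre and the new quaternary C–O centre relative to each other; the bromonium face relative to the existing carbinol centre is only weakly substrate-controlled, so 20 is expected together with its bromonium-face diastereomer and must be separated from it.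

**Compound list**

1 | 3-methylbut-3-en-2-ol (racemic) | CC(O)C(C)=C | starting material
2 | triethyl orthoacetate | CC(OCC)(OCC)OCC | starting material
3 | ethyl (4E)-4-methylhex-4-enoate | CCOC(=O)CC/C(C)=C/C | intermediate
4 | (4E)-4-methylhex-4-enal | O=CCC/C(C)=C/C | intermediate (not isolated)
5 | (5E)-5-methylhept-5-en-1-yne | C#CCC/C(C)=C/C | intermediate
6 | [(1E,5E)-2,5-dimethylhepta-1,5-dien-1-yl]dimethylalane | C[Al](C)/C=C(\C)CC/C(C)=C/C | intermediate (not isolated)
7 | lithium butyl[(1E,5E)-2,5-dimethylhepta-1,5-dien-1-yl]dimethylalanate | [Li+].CCCC[Al-](C)(C)/C=C(\C)CC/C(C)=C/C | intermediate (not isolated)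
8 | (2E,6E)-3,6-dimethylocta-2,6-dien-1-ol | OC/C=C(\C)CC/C(C)=C/C | intermediate
9 | [(2R,3R)-3-methyl-3-[(3E)-3-methylpent-3-en-1-yl]oxiran-2-yl]methanol | OC[C@H]1O[C@]1(C)CC/C(C)=C/C | intermediate
10 | (2S,3R)-3-methyl-3-[(3E)-3-methylpent-3-en-1-yl]oxirane-2-carbaldehyde | O=C[C@H]1O[C@]1(C)CC/C(C)=C/C | intermediate
11 | (2R,3R)-2-ethenyl-3-methyl-3-[(3E)-3-methylpent-3-en-1-yl]oxirane | C=C[C@H]1O[C@]1(C)CC/C(C)=C/C | intermediate
12 | C4 cyclohexyl cation with C1–O–BF3 (O, vinyl and C3-methyl all equatorial) | C=C[C@@H]1[C@@H](C)[C+](C)CC[C@@]1(C)O[B-](F)(F)F | intermediate (not isolated)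
13 | (1R,2R,3R,4S)-2-ethenyl-1,3,4-trimethyl-7-oxabicyclo[2.2.1]heptane | C=C[C@@H]1[C@@H](C)[C@]2(C)CC[C@@]1(C)O2 | intermediate
14 | (S)-(+)-linalool, (3S)-3,7-dimethylocta-1,6-dien-3-ol | C=C[C@@](C)(O)CCC=C(C)C | starting material
15 | (5S)-5-ethenyl-5-methyloxolan-2-ol (anomer mixture) | C=C[C@]1(C)CCC(O)O1 | intermediate
16 | (3S)-6,6-dibromo-3-methylhexa-1,5-dien-3-ol | C=C[C@@](C)(O)CCC=C(Br)Br | intermediate
17 | 9-{2-[(1R,2R,3R,4S)-1,3,4-trimethyl-7-oxabicyclo[2.2.1]heptan-2-yl]ethyl}-9-borabicyclo[3.3.1]nonane | C(C[C@@H]1[C@@H](C)[C@]2(C)CC[C@@]1(C)O2)B1C2CCCC1CCC2 | intermediate (not isolated)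
18 | (3S,5Z)-6-bromo-3-methyl-8-[(1R,2R,3R,4S)-1,3,4-trimethyl-7-oxabicyclo[2.2.1]heptan-2-yl]octa-1,5-dien-3-ol | C=C[C@@](C)(O)CC/C=C(\Br)CC[C@@H]1[C@@H](C)[C@]2(C)CC[C@@]1(C)O2 | intermediate
19 | (3S,5E)-3,6-dimethyl-8-[(1R,2R,3R,4S)-1,3,4-trimethyl-7-oxabicyclo[2.2.1]heptan-2-yl]octa-1,5-dien-3-ol | C=C[C@@](C)(O)CC/C=C(\C)CC[C@@H]1[C@@H](C)[C@]2(C)CC[C@@]1(C)O2 | intermediate
20 | dactylopyranoid | C=C[C@]1(C)CC[C@@H](Br)[C@](C)(CC[C@@H]2[C@@H](C)[C@]3(C)CC[C@@]2(C)O3)O1 | target

**Total step count:** 12. **Longest linear sequence:** 10 (steps 1–7, then 10–12).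

**Steps most likely to fail**

Step 7. The risk is ionisation toward the tertiary carbon followed by a 1,2-hydride shift (Meinwald rearrangement), a pinacol-type shift within the allyl cation, proton loss from the cyclohexyl cation before the ether closes, or loss of the anti opening if the allyl cation becomes free. The fallback sets out from 11 and replaces the epoxide electrophile by an allyl–iridium electrophile. Palladium-catalysed hydrolysis (Pd2(dba)3, PPh3, Et3B cat., NaHCO3, H2O/CH2Cl2) should open only the allylic C–O bond, with retention, to the diol (3R,4R,7E)-4,7-dimethylnona-1,7-diene-3,4-diol F1, leaving the tertiary carbinol untouched. An iridium-catalysed, allylic-alcohol-initiated cyclisation ([Ir(cod)Cl]2, chiral phosphoramidite–olefin ligand of the enantiomer that gives the 2R centre, Zn(OTf)2, ClCH2CH2Cl, rt) then lets the alkene add to the branched allyl terminus in the same chair, and the tertiary hydroxyl closes the bridge. Here C2 is fixed by the ligand instead of by an SN2 event. The sequence returns to the route at 13.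

Step 12. The risk is poor facial selectivity of bromonium formation relative to the distant carbinol centre, together with competing 5-exo closure to a tetrahydrofuran. The fallback sets out from 19 and fixes the bromonium configuration by reagent control. Shi epoxidation (ketone enantiomer chosen for the S,S-epoxide, expected to be the L-series catalyst; KHSO5, K2CO3 buffer, MeCN/H2O, 0 °C) should give the epoxide (3S)-3-methyl-5-[(2S,3S)-3-methyl-3-{2-[(1R,2R,3R,4S)-1,3,4-trimethyl-7-oxabicyclo[2.2.1]heptan-2-yl]ethyl}oxiran-2-yl]pent-1-en-3-ol F2. Bromide opening at the secondary carbon with inversion (Li2NiBr4, THF) gives the bromohydrin (3S,6R,7S)-6-bromo-3,7-dimethyl-9-[(1R,2R,3R,4S)-1,3,4-trimethyl-7-oxabicyclo[2.2.1]heptan-2-yl]non-1-ene-3,7-diol F3. Ionisation of its bromine-flanked tertiary carbinol with neighbouring-bromine participation (SnCl4, CH2Cl2, −78 °C) regenerates a single bromonium ion, which the other tertiary hydroxyl captures 6-endo. The sequence returns to the route at 20.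

Step 10. The risk is unselective or double oxidative addition at the dibromoalkene, base-induced elimination to a bromoalkyne, and slow transmetalation of the hindered alkylborane. The fallback sets out from 13 and uses an alkylzinc nucleophile. Hydroboration–oxidation (9-BBN-H; NaOH, H2O2) gives the alcohol 2-[(1R,2R,3R,4S)-1,3,4-trimethyl-7-oxabicyclo[2.2.1]heptan-2-yl]ethanol F4. Appel iodination (PPh3, I2, imidazole) gives the iodide (1R,2R,3R,4S)-2-(2-iodoethyl)-1,3,4-trimethyl-7-oxabicyclo[2.2.1]heptane F5. Zinc insertion (Zn dust, LiCl, THF) gives the alkylzinc iodide {2-[(1R,2R,3R,4S)-1,3,4-trimethyl-7-oxabicyclo[2.2.1]heptan-2-yl]ethyl}zinc iodide F6, which is used in excess in a trans-selective Negishi monoalkylation of 16 (PdCl2(DPEphos), THF/DMF). The sequence returns to the route at 18.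

**Further compounds**

F1 | step 7 | (3R,4R,7E)-4,7-dimethylnona-1,7-diene-3,4-diol | C=C[C@@H](O)[C@](C)(O)CC/C(C)=C/C
F2 | step 12 | (3S)-3-methyl-5-[(2S,3S)-3-methyl-3-{2-[(1R,2R,3R,4S)-1,3,4-trimethyl-7-oxabicyclo[2.2.1]heptan-2-yl]ethyl}oxiran-2-yl]pent-1-en-3-ol | C=C[C@@](C)(O)CC[C@@H]1O[C@@]1(C)CC[C@@H]2[C@@H](C)[C@]3(C)CC[C@@]2(C)O3
F3 | step 12 | (3S,6R,7S)-6-bromo-3,7-dimethyl-9-[(1R,2R,3R,4S)-1,3,4-trimethyl-7-oxabicyclo[2.2.1]heptan-2-yl]non-1-ene-3,7-diol | C=C[C@@](C)(O)CC[C@@H](Br)[C@](C)(CC[C@@H]1[C@@H](C)[C@]2(C)CC[C@@]1(C)O2)O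
F4 | step 10 | 2-[(1R,2R,3R,4S)-1,3,4-trimethyl-7-oxabicyclo[2.2.1]heptan-2-yl]ethanol | OCC[C@@H]1[C@@H](C)[C@]2(C)CC[C@@]1(C)O2
F5 | step 10 | (1R,2R,3R,4S)-2-(2-iodoethyl)-1,3,4-trimethyl-7-oxabicyclo[2.2.1]heptane | ICC[C@@H]1[C@@H](C)[C@]2(C)CC[C@@]1(C)O2
F6 | step 10 | {2-[(1R,2R,3R,4S)-1,3,4-trimethyl-7-oxabicyclo[2.2.1]heptan-2-yl]ethyl}zinc iodide | I[Zn]CC[C@@H]1[C@@H](C)[C@]2(C)CC[C@@]1(C)O2
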